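**Plan**

- Locants: flavone 1 is the 5-hydroxy-7,4'-dimethoxyflavone unit (plain and primed locants). Flavone 2 is the apigenin unit (double- and triple-primed locants). The two are joined C3-C6''.
- Cuts, in order: three O-benzyl groups and the peri 5-O-methyl group; C4''-C4a'' and O1''-C2'' of the pyranone ring of flavone 2; the C3-C6'' biaryl bond; O1-C2 of flavone 1, back to an aryl ynone.
- Enabling feature: ring A'' is a phloroglucinol ring in which O1'' lies para to C6'', the carbon bearing flavone 1, and C4a'' and C8'' are the two CH carbons ortho to that oxygen. A 4-flavonyl-3,5-dioxygenated phenol is therefore symmetric and lacks only an aroylacetyl C3 unit.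
- Control: the two oxygens beside the flavonyl group (later O5'' and O7'') stay benzylated. Only the para hydroxyl can become O1'', so the 8''-linked isomer is excluded by structure.
- Forward order: pyranone ring of flavone 1 by iodocyclisation, ring A'' attached by Suzuki-Miyaura coupling, pyranone ring of flavone 2 by thermal annulation, then one global ether cleavage.
- Stereochemistry: the target has no stereocentre. The single carbinol centre made on the way is oxidised away at once.

Key step: step 8

Assumption: the SMILES carries no stereodescriptor, so the hindered C3-C6'' axis is treated as unspecified and material containing it is made as the racemate.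

**Step 1**
Reactants: 1 4-ethynylanisole; 2 2,4,6-trimethoxybenzaldehyde
Product: 4 rac-3-(4-methoxyphenyl)-1-(2,4,6-trimethoxyphenyl)prop-2-yn-1-ol, via lithium acetylide 3 (not isolated)
Conditions: 1, n-BuLi, THF, −78 °C; then 2, −78 to 0 °C; aq NH4Cl
Reagents that add atoms: none
Why: 1,2-addition of a lithium acetylide to an aromatic aldehyde is reliable even with two ortho methoxy groups, and the carbinol centre forms as a racemate that step 2 erases.

**Step 2**
Reactants: 4 rac-3-(4-methoxyphenyl)-1-(2,4,6-trimethoxyphenyl)prop-2-yn-1-ol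
Product: 5 3-(4-methoxyphenyl)-1-(2,4,6-trimethoxyphenyl)prop-2-yn-1-one
Conditions: MnO2 (activated, excess), CH2Cl2, rt
Reagents that add atoms: none
Why: activated MnO2 oxidises benzylic-propargylic alcohols under neutral conditions, which spares this easily ionised, electron-rich carbinol from acid.

**Step 3**
Reactants: 5 3-(4-methoxyphenyl)-1-(2,4,6-trimethoxyphenyl)prop-2-yn-1-one
Product: 6 3-iodo-5,7-dimethoxy-2-(4-methoxyphenyl)-4H-chromen-4-one
Conditions: ICl (1.2 equiv), CH2Cl2, −78 °C
Reagents that add atoms: iodine monochloride, ClI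
Why: in this electrophilic iodocyclisation of an ortho-methoxyaryl ynone, ICl activates the alkyne, one of the two equivalent ortho methoxy oxygens attacks 6-endo-dig at the anisyl-bearing carbon and chloride removes its methyl group, which fixes iodine at C3, while low temperature and near-stoichiometric ICl guard ring A against iodination.

**Step 4**
Reactants: 7 3,5-bis(benzyloxy)phenol
Product: 8 [3,5-bis(benzyloxy)phenoxy]triisopropylsilane
Conditions: TIPSCl, imidazole, DMF, rt
Reagents that add atoms: chlorotriisopropylsilane, CC(C)[Si](Cl)(C(C)C)C(C)C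
Why: this is a standard phenol silylation, and the bulky, non-coordinating silyl group is chosen because it shields its two neighbouring CH positions in step 5 and later leaves with fluoride without touching benzyl ethers.

**Step 5**
Reactants: 8 [3,5-bis(benzyloxy)phenoxy]triisopropylsilane
Product: 11 [2,6-bis(benzyloxy)-4-(triisopropylsilyloxy)phenyl]boronic acid, via aryllithium 9 (not isolated), via lithium arylborate 10 (not isolated)
Conditions: n-BuLi, THF, 0 °C; B(OiPr)3, −78 °C to rt; aq NH4Cl
Reagents that add atoms: triisopropyl borate, CC(C)OB(OC(C)C)OC(C)C; water, O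
Why: in this directed ortho-metalation the proton between the two benzyloxy groups is the most acidic and lies between two coordinating oxygens, whereas the positions beside the silyl ether are shielded, so lithiation and borate trapping should mark the carbon para to the silyloxy group.

**Step 6**
Reactants: 6 3-iodo-5,7-dimethoxy-2-(4-methoxyphenyl)-4H-chromen-4-one; 11 [2,6-bis(benzyloxy)-4-(triisopropylsilyloxy)phenyl]boronic acid
Product: 12 3-[2,6-bis(benzyloxy)-4-(triisopropylsilyloxy)phenyl]-5,7-dimethoxy-2-(4-methoxyphenyl)-4H-chromen-4-one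
Conditions: Pd(OAc)2, SPhos, K3PO4, toluene/H2O, 90 °C
Reagents that add atoms: none
Why: in this Suzuki-Miyaura coupling of a 3-iodoflavone the electron-poor C-I bond adds readily to zerovalent palladium, and the bulky, electron-rich biaryl phosphine SPhos is the established remedy for di-ortho-alkoxy boronic acids and crowded reductive eliminations.

**Step 7**
Reactants: 12 3-[2,6-bis(benzyloxy)-4-(triisopropylsilyloxy)phenyl]-5,7-dimethoxy-2-(4-methoxyphenyl)-4H-chromen-4-one
Product: 13 3-[2,6-bis(benzyloxy)-4-hydroxyphenyl]-5,7-dimethoxy-2-(4-methoxyphenyl)-4H-chromen-4-one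
Conditions: TBAF, AcOH, THF, 0 °C
Reagents that add atoms: none
Why: fluoride cleaves the Si-O bond selectively, and acetic acid buffering keeps the medium from turning basic enough to open the chromone ring.

**Step 8**
Reactants: 13 3-[2,6-bis(benzyloxy)-4-hydroxyphenyl]-5,7-dimethoxy-2-(4-methoxyphenyl)-4H-chromen-4-one; 14 ethyl 3-[4-(benzyloxy)phenyl]-3-oxopropanoate
Product: 18 5,7-bis(benzyloxy)-2-[4-(benzyloxy)phenyl]-6-[5,7-dimethoxy-2-(4-methoxyphenyl)-4-oxo-4H-chromen-3-yl]-4H-chromen-4-one, via aroylketene 15 (not isolated), via aryl aroylacetate 16 (not isolated), via ortho-hydroxyaryl diketone 17 (not isolated)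
Conditions: 14 (3 equiv, in portions), Ph2O, 240 °C, Ar stream to carry off EtOH and H2O, no catalyst
Reagents that add atoms: none
Why: At about 240 °C ketoester 14 loses ethanol to give aroylketene 15, which the only hydroxyl of 13 traps as ester 16; this trapping is reversible at that temperature, and the acyl group settles on one of the two equivalent ortho carbons (thermal Fries-type shift) as the hydrogen-bonded diketone 17, which forms C4''-C4a''. The phenolic oxygen of 17 then adds to the aryl ketone carbonyl (6-exo-trig hemiketalisation) and water is lost, which forms O1''-C2'' and closes the pyranone ring. The closest known reaction type is the uncatalysed thermal condensation of phenols with β-ketoesters to chromones (Mentzer pyrone synthesis, the acid-free relative of the Simonis reaction), well established for phloroglucinol and its ethers with aroylacetates. No stereocentre is created; the C3-C6'' axis becomes unsymmetrically substituted and is obtained racemic. The step needs the oxygen para to the flavonyl group to become O1'', and because both oxygens beside the flavonyl group are benzyl ethers, closure to the 8''-linked isomer and oxa-Michael attack of a flanking phenol on C2 of flavone 1 are excluded by structure instead of being left to steric bias. Flavone 1 carries no free hydroxyl and its ring A is deactivated by C4=O, so it offers the ketene no productive site, and the absence of acid keeps the Pechmann route to a 4-arylcoumarin closed.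

**Step 9**
Reactants: 18 5,7-bis(benzyloxy)-2-[4-(benzyloxy)phenyl]-6-[5,7-dimethoxy-2-(4-methoxyphenyl)-4-oxo-4H-chromen-3-yl]-4H-chromen-4-one
Product: 19 5,7-dihydroxy-6-[5-hydroxy-7-methoxy-2-(4-methoxyphenyl)-4-oxo-4H-chromen-3-yl]-2-(4-hydroxyphenyl)-4H-chromen-4-one (target)
Conditions: BCl3, C6HMe5, CH2Cl2, −78 to 0 °C; then H2O
Reagents that add atoms: none
Why: BCl3 with pentamethylbenzene as benzyl-cation trap is an established non-reductive cleavage of aryl benzyl ethers, and on warming the same reagent, chelated between C4=O and the peri oxygen, should remove only the 5-O-methyl group and leave the unchelated 7- and 4'-methyl ethers in place.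

**Compound list**

1 | 4-ethynylanisole | C#Cc1ccc(OC)cc1 | starting material
2 | 2,4,6-trimethoxybenzaldehyde | COc1cc(OC)c(C=O)c(OC)c1 | starting material
3 | lithium (4-methoxyphenyl)acetylide | [Li]C#Cc1ccc(OC)cc1 | intermediate
4 | rac-3-(4-methoxyphenyl)-1-(2,4,6-trimethoxyphenyl)prop-2-yn-1-ol | COc1ccc(C#CC(O)c2c(OC)cc(OC)cc2OC)cc1 | intermediate
5 | 3-(4-methoxyphenyl)-1-(2,4,6-trimethoxyphenyl)prop-2-yn-1-one | COc1ccc(C#CC(=O)c2c(OC)cc(OC)cc2OC)cc1 | intermediate
6 | 3-iodo-5,7-dimethoxy-2-(4-methoxyphenyl)-4H-chromen-4-one | COc1ccc(-c2oc3cc(OC)cc(OC)c3c(=O)c2I)cc1 | intermediate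
7 | 3,5-bis(benzyloxy)phenol | Oc1cc(OCc2ccccc2)cc(OCc2ccccc2)c1 | starting material
8 | [3,5-bis(benzyloxy)phenoxy]triisopropylsilane | CC(C)[Si](Oc1cc(OCc2ccccc2)cc(OCc2ccccc2)c1)(C(C)C)C(C)C | intermediate
9 | [2,6-bis(benzyloxy)-4-(triisopropylsilyloxy)phenyl]lithium | [Li]c1c(OCc2ccccc2)cc(O[Si](C(C)C)(C(C)C)C(C)C)cc1OCc1ccccc1 | intermediate
10 | lithium [2,6-bis(benzyloxy)-4-(triisopropylsilyloxy)phenyl]triisopropoxyborate | [Li+].CC(C)O[B-](OC(C)C)(OC(C)C)c1c(OCc2ccccc2)cc(O[Si](C(C)C)(C(C)C)C(C)C)cc1OCc1ccccc1 | intermediate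
11 | [2,6-bis(benzyloxy)-4-(triisopropylsilyloxy)phenyl]boronic acid | OB(O)c1c(OCc2ccccc2)cc(O[Si](C(C)C)(C(C)C)C(C)C)cc1OCc1ccccc1 | intermediate
12 | 3-[2,6-bis(benzyloxy)-4-(triisopropylsilyloxy)phenyl]-5,7-dimethoxy-2-(4-methoxyphenyl)-4H-chromen-4-one | COc1ccc(-c2oc3cc(OC)cc(OC)c3c(=O)c2-c2c(OCc3ccccc3)cc(O[Si](C(C)C)(C(C)C)C(C)C)cc2OCc2ccccc2)cc1 | intermediate
13 | 3-[2,6-bis(benzyloxy)-4-hydroxyphenyl]-5,7-dimethoxy-2-(4-methoxyphenyl)-4H-chromen-4-one | COc1ccc(-c2oc3cc(OC)cc(OC)c3c(=O)c2-c2c(OCc3ccccc3)cc(O)cc2OCc2ccccc2)cc1 | intermediate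
14 | ethyl 3-[4-(benzyloxy)phenyl]-3-oxopropanoate | CCOC(=O)CC(=O)c1ccc(OCc2ccccc2)cc1 | starting material
15 | 3-[4-(benzyloxy)phenyl]-3-oxoprop-1-en-1-one (aroylketene) | O=C=CC(=O)c1ccc(OCc2ccccc2)cc1 | intermediate
16 | 3,5-bis(benzyloxy)-4-[5,7-dimethoxy-2-(4-methoxyphenyl)-4-oxo-4H-chromen-3-yl]phenyl 3-[4-(benzyloxy)phenyl]-3-oxopropanoate | COc1ccc(-c2oc3cc(OC)cc(OC)c3c(=O)c2-c2c(OCc3ccccc3)cc(OC(=O)CC(=O)c3ccc(OCc4ccccc4)cc3)cc2OCc2ccccc2)cc1 | intermediate
17 | 1-{2,4-bis(benzyloxy)-3-[5,7-dimethoxy-2-(4-methoxyphenyl)-4-oxo-4H-chromen-3-yl]-6-hydroxyphenyl}-3-[4-(benzyloxy)phenyl]propane-1,3-dione | COc1ccc(-c2oc3cc(OC)cc(OC)c3c(=O)c2-c2c(OCc3ccccc3)cc(O)c(C(=O)CC(=O)c3ccc(OCc4ccccc4)cc3)c2OCc2ccccc2)cc1 | intermediate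
18 | 5,7-bis(benzyloxy)-2-[4-(benzyloxy)phenyl]-6-[5,7-dimethoxy-2-(4-methoxyphenyl)-4-oxo-4H-chromen-3-yl]-4H-chromen-4-one | COc1ccc(-c2oc3cc(OC)cc(OC)c3c(=O)c2-c2c(OCc3ccccc3)cc3oc(-c4ccc(OCc5ccccc5)cc4)cc(=O)c3c2OCc2ccccc2)cc1 | intermediate
19 | 5,7-dihydroxy-6-[5-hydroxy-7-methoxy-2-(4-methoxyphenyl)-4-oxo-4H-chromen-3-yl]-2-(4-hydroxyphenyl)-4H-chromen-4-one | COc1ccc(-c2oc3cc(OC)cc(O)c3c(=O)c2-c2c(O)cc3oc(-c4ccc(O)cc4)cc(=O)c3c2O)cc1 | target

**Step count**

Total step count: 9.
Longest linear sequence: 7 (steps 1, 2, 3, 6, 7, 8, 9).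

**Steps most likely to fail**

**Step 8.**
- What may go wrong: the crowded phenol may trap the ketene so slowly that self-condensation of the ketene consumes 14. The acyl shift may stall at the O-acyl stage, or the ester may close in the Pechmann sense. Long heating may also begin to cleave benzyl ethers.
- Fallback, from 13 back to 18: the carbonyl carbon is brought in as CO instead of by acyl transfer. Mono-iodination ortho to the free hydroxyl (NIS, 1 equiv, MeCN, 0 °C; ring A'' is by far the most activated arene) should give 3-[2,6-bis(benzyloxy)-4-hydroxy-3-iodophenyl]-5,7-dimethoxy-2-(4-methoxyphenyl)-4H-chromen-4-one F1. Carbonylative Sonogashira coupling with commercial 1-(benzyloxy)-4-ethynylbenzene (PdCl2(dppf), CO, Et2NH, 60 to 100 °C) passes through 1-{2,4-bis(benzyloxy)-3-[5,7-dimethoxy-2-(4-methoxyphenyl)-4-oxo-4H-chromen-3-yl]-6-hydroxyphenyl}-3-[4-(benzyloxy)phenyl]prop-2-yn-1-one F2. This ynone closes 6-endo-dig in the amine medium to 18, and the blocking groups again leave only one oxygen for the closure.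

**Step 6.**
- What may go wrong: protodeboronation of the electron-rich, di-ortho-alkoxy boronic acid may outrun transmetalation. Reductive elimination to a bond with four ortho substituents may be slow enough for deiodination of 6 to take over.
- Fallback, from 11 back to 12: the order of the two arylations of the chromone is inverted, so the hindered bond is made while C2 still carries hydrogen. Commercial 1-(2-hydroxy-4,6-dimethoxyphenyl)ethanone is condensed with DMF dimethyl acetal to (E)-3-(dimethylamino)-1-(2-hydroxy-4,6-dimethoxyphenyl)prop-2-en-1-one F3. I2 in CHCl3 cyclises this to 3-iodo-5,7-dimethoxy-4H-chromen-4-one F4. Suzuki-Miyaura coupling of F4 with 11, now an isoflavone-type coupling with only three ortho substituents, should give 3-[2,6-bis(benzyloxy)-4-(triisopropylsilyloxy)phenyl]-5,7-dimethoxy-4H-chromen-4-one F5. Zincation of the acidic C2-H with TMPZnCl·LiCl in THF gives chloro{3-[2,6-bis(benzyloxy)-4-(triisopropylsilyloxy)phenyl]-5,7-dimethoxy-4-oxo-4H-chromen-2-yl}zinc F6. Negishi coupling with 4-iodoanisole (Pd2(dba)3, SPhos, THF, 50 °C) then delivers 12.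

**Step 5.**
- What may go wrong: deprotonation of a benzylic CH2 group followed by a [1,2]-Wittig shift may compete with ring lithiation, or lithiation may stay incomplete.
- Fallback, from 8 back to 9: deprotonation is replaced by halogen-metal exchange. Hydrogenolysis of both benzyl ethers of 8 (H2, Pd/C, EtOAc) gives 5-(triisopropylsilyloxy)benzene-1,3-diol F7. Iodination with I2 and NaHCO3 in aqueous THF at 0 °C, conditions that send iodine between the two hydroxyls of resorcinols, should give 2-iodo-5-(triisopropylsilyloxy)benzene-1,3-diol F8. Re-benzylation (BnBr, K2CO3, acetone, reflux) gives [3,5-bis(benzyloxy)-4-iodophenoxy]triisopropylsilane F9. Iodine-lithium exchange with n-BuLi at −78 °C is much faster than any deprotonation and returns to aryllithium 9.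

**Further compounds**

F1 | step 8 | 3-[2,6-bis(benzyloxy)-4-hydroxy-3-iodophenyl]-5,7-dimethoxy-2-(4-methoxyphenyl)-4H-chromen-4-one | COc1ccc(-c2oc3cc(OC)cc(OC)c3c(=O)c2-c2c(OCc3ccccc3)cc(O)c(I)c2OCc2ccccc2)cc1
F2 | step 8 | 1-{2,4-bis(benzyloxy)-3-[5,7-dimethoxy-2-(4-methoxyphenyl)-4-oxo-4H-chromen-3-yl]-6-hydroxyphenyl}-3-[4-(benzyloxy)phenyl]prop-2-yn-1-one | COc1ccc(-c2oc3cc(OC)cc(OC)c3c(=O)c2-c2c(OCc3ccccc3)cc(O)c(C(=O)C#Cc3ccc(OCc4ccccc4)cc3)c2OCc2ccccc2)cc1
F3 | step 6 | (E)-3-(dimethylamino)-1-(2-hydroxy-4,6-dimethoxyphenyl)prop-2-en-1-one | CN(C)/C=C/C(=O)c1c(O)cc(OC)cc1OC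
F4 | step 6 | 3-iodo-5,7-dimethoxy-4H-chromen-4-one | COc1cc(OC)c2c(=O)c(I)coc2c1
F5 | step 6 | 3-[2,6-bis(benzyloxy)-4-(triisopropylsilyloxy)phenyl]-5,7-dimethoxy-4H-chromen-4-one | COc1cc(OC)c2c(=O)c(-c3c(OCc4ccccc4)cc(O[Si](C(C)C)(C(C)C)C(C)C)cc3OCc3ccccc3)coc2c1
F6 | step 6 | chloro{3-[2,6-bis(benzyloxy)-4-(triisopropylsilyloxy)phenyl]-5,7-dimethoxy-4-oxo-4H-chromen-2-yl}zinc | COc1cc(OC)c2c(=O)c(-c3c(OCc4ccccc4)cc(O[Si](C(C)C)(C(C)C)C(C)C)cc3OCc3ccccc3)c([Zn]Cl)oc2c1
F7 | step 5 | 5-(triisopropylsilyloxy)benzene-1,3-diol | CC(C)[Si](Oc1cc(O)cc(O)c1)(C(C)C)C(C)C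
F8 | step 5 | 2-iodo-5-(triisopropylsilyloxy)benzene-1,3-diol | CC(C)[Si](Oc1cc(O)c(I)c(O)c1)(C(C)C)C(C)C
F9 | step 5 | [3,5-bis(benzyloxy)-4-iodophenoxy]triisopropylsilane | CC(C)[Si](Oc1cc(OCc2ccccc2)c(I)c(OCc2ccccc2)c1)(C(C)C)C(C)C
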